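Eschscholtzxanthin is C2-symmetric: two (S)-3-hydroxy-cyclohexenylidene rings cap a C20 octaene. Everything rests on cutting the two equivalent sp2–sp2 single bonds C7–C8 and C7'–C8' (carotenoid numbering), each the central bond of the diene made of the exocyclic ring double bond C6=C7 and the chain double bond C8=C9. One twofold Suzuki–Miyaura coupling joins two C10 ring alkenylboronates (from ketoisophorone) to a C20 bis(enol triflate) and gives the unprotected dodecaene directly. The bis(triflate) comes from crocetin dialdehyde, the natural C20 dial, by a two-electron reduction that moves every chain double bond into the retro positions.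

Key step: step 4

Assumption: all-E crocetin dialdehyde and bis[(pinacolato)boryl]methane are bought; carotenoid numbering (ring C1–C6, chain C7–C15, primed for the second half) is used for positions in the target and in the C20, C30 and C40 compounds.

**Step 1**
Reactants: 1 ketoisophorone (2,6,6-trimethylcyclohex-2-ene-1,4-dione)
Product: 2 (4S)-4-hydroxy-2,6,6-trimethylcyclohex-2-en-1-one
Conditions: RuCl[(S,S)-TsDPEN](p-cymene) (1 mol %), KOH (2 mol %), i-PrOH, 25 °C
Reagents that add atoms: none
Why: Noyori-type asymmetric transfer hydrogenation by outer-sphere, metal–ligand bifunctional hydride transfer; the enone-type C4 carbonyl is far more accessible than the C1 carbonyl wedged between the quaternary carbon and the methyl-bearing alkene carbon, and the (S,S)-ligand is expected to orient the C2=C3 π-system like the aryl group of an aryl ketone and so give the (4S)-alcohol (the mirror-image catalyst would serve if the sense proved opposite).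

**Step 2**
Reactants: 2 (4S)-4-hydroxy-2,6,6-trimethylcyclohex-2-en-1-one; 3 bis[(pinacolato)boryl]methane
Product: 4 (1S,4E)-3,5,5-trimethyl-4-[(4,4,5,5-tetramethyl-1,3,2-dioxaborolan-2-yl)methylidene]cyclohex-2-en-1-ol
Conditions: LiTMP (2.3 equiv), 3 (1.3 equiv), THF, 0 °C; then 2, −78 °C to 25 °C; aqueous work-up; chromatography on Et3N-deactivated silica to separate the E isomer
Reagents that add atoms: none
Why: Boron–Wittig olefination, in which the lithiated geminal bis(boronate) adds 1,2 to the only carbonyl group of the lithium alkoxide of 2 (the alkoxide, formed first, shields the carbinol hydrogen from γ-deprotonation, so the stereocentre is kept) and syn B–O elimination gives the exocyclic alkenylboronate; the two flanks of the carbonyl carbon are of similar size, so both double-bond geometries can form and the (E)-isomer needed (boron on the side of the gem-dimethyl carbon) is to be isolated by chromatography and assigned by NOE.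

**Step 3**
Reactants: 5 crocetin dialdehyde (all-E 2,6,11,15-tetramethylhexadeca-2,4,6,8,10,12,14-heptaenedial)
Product: 7 C20 bis(enol triflate) (all-E 2,6,11,15-tetramethylhexadeca-1,3,5,7,9,11,13,15-octaene-1,16-diyl bis(trifluoromethanesulfonate)), via dilithium octaenediolate 6 (not isolated)
Conditions: lithium naphthalenide (2.05 equiv), THF, −78 °C, argon, dark; then PhNTf2 (2.3 equiv), −78 to 0 °C; pH 7 work-up, used at once
Reagents that add atoms: N-phenylbis(trifluoromethanesulfonimide), O=S(=O)(N(c1ccccc1)S(=O)(=O)C(F)(F)F)C(F)(F)F
Why: Proposed new method: two single-electron transfers to the fully conjugated dialdehyde (a vinylogous 1,2-dicarbonyl compound) should give the closed-shell dienediolate 6, in which every chain double bond has moved by one position (C8=C9 through C9'=C8'), and the hard sulfonyl-transfer reagent traps both oxygen atoms so that the retro-octaene is fixed as the bis(enol triflate); the all-E geometry is expected because the s-trans single bonds of 5 become the new double bonds, and the closest known reaction types are the dissolving-metal reduction of enones to enolates with trapping as enol triflates and the reductive O-functionalisation of quinones and ene-1,4-diones.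

**Step 4**
Reactants: 4 (1S,4E)-alkenylboronate (2.3 equiv); 7 C20 bis(enol triflate)
Product: 9 (3S,3'S,6E,6'E)-eschscholtzxanthin, via C30 monotriflate 8 (not isolated)
Conditions: Pd(OAc)2 (5 mol %), SPhos (10 mol %), K3PO4 (4 equiv), THF/H2O 10:1, 25 °C, degassed, dark; crystallisation
Reagents that add atoms: none
Why: Twofold Suzuki–Miyaura coupling: zerovalent palladium inserts into the C8–O bond of the enol triflate, the phosphate-activated boronate 4 transfers its C7 carbon to divalent palladium, and reductive elimination forms the C7–C8 single bond, after which the C30 monotriflate 8 repeats the cycle at C8' with a second molecule of 4. The closest known reaction type is the coupling of alkenyl triflates with alkenylboronates used for retinoid and carotenoid polyenes. No ring is closed and no stereocentre is created, so the two (S)-carbinol centres from step 1 are carried through unchanged. The step needs retention of double-bond geometry on both partners, which transmetalation and reductive elimination at sp2 carbon secure, so the 6E geometry of 4 and the 8E geometry of 7 reappear in 9. No site selectivity is required because the C2 symmetry of 7 makes its two triflates equivalent, and the free hydroxyl groups are inert to the mild phosphate base. The coupling completes the dodecaene chromophore in the same operation, so no protecting group and no later redox step are needed.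

**Compound list**
1 | ketoisophorone (2,6,6-trimethylcyclohex-2-ene-1,4-dione) | `CC1=CC(=O)CC(C)(C)C1=O` | starting material
2 | (4S)-4-hydroxy-2,6,6-trimethylcyclohex-2-en-1-one | `CC1=C[C@@H](O)CC(C)(C)C1=O` | intermediate
3 | bis[(pinacolato)boryl]methane | `CC1(C)OB(CB2OC(C)(C)C(C)(C)O2)OC1(C)C` | starting material
4 | (1S,4E)-3,5,5-trimethyl-4-[(4,4,5,5-tetramethyl-1,3,2-dioxaborolan-2-yl)methylidene]cyclohex-2-en-1-ol | `CC1=C[C@@H](O)CC(C)(C)\C1=C/B2OC(C)(C)C(C)(C)O2` | intermediate
5 | crocetin dialdehyde, (2E,4E,6E,8E,10E,12E,14E)-2,6,11,15-tetramethylhexadeca-2,4,6,8,10,12,14-heptaenedial | `O=C/C(C)=C/C=C/C(C)=C/C=C/C=C(C)/C=C/C=C(C)/C=O` | starting material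
6 | dilithium (1E,3E,5E,7E,9E,11E,13E,15E)-2,6,11,15-tetramethylhexadeca-1,3,5,7,9,11,13,15-octaene-1,16-diolate | `[Li+].[Li+].[O-]/C=C(C)/C=C/C=C(C)/C=C/C=C/C(C)=C/C=C/C(C)=C/[O-]` | intermediate
7 | (1E,3E,5E,7E,9E,11E,13E,15E)-2,6,11,15-tetramethylhexadeca-1,3,5,7,9,11,13,15-octaene-1,16-diyl bis(trifluoromethanesulfonate) | `FC(F)(F)S(=O)(=O)O/C=C(C)/C=C/C=C(C)/C=C/C=C/C(C)=C/C=C/C(C)=C/OS(=O)(=O)C(F)(F)F` | intermediate
8 | C30 monotriflate: one (S)-hydroxycyclohexenylidene ring joined through C7–C8 (6E) to the all-E C20 octaene, whose other end still carries the enol triflate at C8' | `CC1=C[C@@H](O)CC(C)(C)\C1=C/C=C(C)/C=C/C=C(C)/C=C/C=C/C(C)=C/C=C/C(C)=C/OS(=O)(=O)C(F)(F)F` | intermediate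
9 | (3S,3'S,6E,6'E)-eschscholtzxanthin, all-E (3S,3'S)-4',5'-didehydro-4,5'-retro-β,β-carotene-3,3'-diol | `CC1=C[C@@H](O)CC(C)(C)\C1=C/C=C(C)/C=C/C=C(C)/C=C/C=C/C(C)=C/C=C/C(C)=C/C=C1/C(C)=C[C@@H](O)CC1(C)C` | target

**Step count and risks**
Total steps: 4. Longest linear sequence: 3 steps (steps 1, 2 and 4; 1 → 2 → 4 → 9).

Steps most likely to fail:

1. Step 3 (bears the label). What may go wrong: over-reduction or dimerisation at the radical-anion stage, sulfonylation at carbon instead of oxygen, electron transfer from the dienediolate to the triflating agent, and hydrolytic loss of the triflate on work-up. The fallback uses known chemistry, sets out from 4 and 5 and comes back at 9. Boronate 4 is silylated (TBSCl, imidazole, DMF) to the silyl ether of the boronate F1, and iodine with NaOH replaces boron by iodine with retention to give the (E)-alkenyl iodide F2. A twofold Nozaki–Hiyama–Kishi addition of F2 to 5 (CrCl2, NiCl2 cat., DMSO) gives the C40 bis-allylic diol F3, which keeps the normal heptaene between the carbinol carbons C8 and C8'. Low-valent titanium (TiCl3/LiAlH4, THF) then removes both of these hydroxyl groups in a vinylogous reductive elimination, the extended case of the known conversion of ene-1,4-diols and diene-1,6-diols into dienes and trienes, and gives the bis(silyl ether) of eschscholtzxanthin F4. TBAF in THF releases 9.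

2. Step 2. What may go wrong: slow 1,2-addition of the bulky boron carbanion to the hindered carbonyl group, competing conjugate addition, and formation of the exocyclic double bond with poor or even adverse E/Z selectivity. The fallback sets out from 2 (and uses 7) and comes back at 9. Wittig methylenation of 2 (Ph3P=CH2 in excess, THF, reflux), which copes with the hindered carbonyl group better, gives the methylidene dienol F5, a partner that has no geometry at C7. A twofold Mizoroki–Heck reaction of F5 with 7 (Pd(OAc)2, P(o-tol)3, Et3N, DMF, 60 °C) forms the C7–C8 bonds by insertion of the terminal C7H2 group into the alkenyl–palladium bond and β-hydride elimination from C7. The geometry at C6 is then adjusted by iodine-catalysed photo-equilibration, and the all-E isomer 9 is collected by crystallisation.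

3. Step 4. What may go wrong: cleavage of the S–O bond of the enol triflate by the aqueous base, protodeboronation of 4, a stalled second coupling, and E/Z isomerisation of the polyene. The fallback sets out from 4 (and uses 7) and comes back at 9. Iodine with NaOH converts 4 with retention into the (E)-alkenyl iodide F6, and (Bu3Sn)2 with Pd(PPh3)4 in toluene gives the (E)-alkenylstannane F7. A twofold Stille coupling of F7 with 7 (Pd2(dba)3, AsPh3, CuI, LiCl, NMP, 25 °C) then forms both C7–C8 bonds without base or water and gives 9.

**Further compounds**
F1 | step 3 | tert-butyldimethylsilyl ether of 4, (S,E)-tert-butyldimethyl{[3,5,5-trimethyl-4-(pinacolborylmethylidene)cyclohex-2-en-1-yl]oxy}silane | `CC1=C[C@@H](O[Si](C)(C)C(C)(C)C)CC(C)(C)\C1=C/B2OC(C)(C)C(C)(C)O2`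
F2 | step 3 | (S,E)-tert-butyl{[4-(iodomethylidene)-3,5,5-trimethylcyclohex-2-en-1-yl]oxy}dimethylsilane | `CC1=C[C@@H](O[Si](C)(C)C(C)(C)C)CC(C)(C)\C1=C/I`
F3 | step 3 | C40 bis-allylic diol: 8,8'-dihydroxy compound with both silylated ring ends (6E,6'E), normal all-E heptaene from C9 to C9', C8 and C8' configuration mixed | `CC1=C[C@@H](O[Si](C)(C)C(C)(C)C)CC(C)(C)\C1=C/C(O)/C(C)=C/C=C/C(C)=C/C=C/C=C(C)/C=C/C=C(C)/C(O)/C=C1/C(C)=C[C@@H](O[Si](C)(C)C(C)(C)C)CC1(C)C`
F4 | step 3 | (3S,3'S,6E,6'E)-eschscholtzxanthin bis(tert-butyldimethylsilyl) ether | `CC1=C[C@@H](O[Si](C)(C)C(C)(C)C)CC(C)(C)\C1=C/C=C(C)/C=C/C=C(C)/C=C/C=C/C(C)=C/C=C/C(C)=C/C=C1/C(C)=C[C@@H](O[Si](C)(C)C(C)(C)C)CC1(C)C`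
F5 | step 2 | (S)-3,5,5-trimethyl-4-methylidenecyclohex-2-en-1-ol | `CC1=C[C@@H](O)CC(C)(C)C1=C`
F6 | step 4 | (1S,4E)-4-(iodomethylidene)-3,5,5-trimethylcyclohex-2-en-1-ol | `CC1=C[C@@H](O)CC(C)(C)\C1=C/I`
F7 | step 4 | (1S,4E)-3,5,5-trimethyl-4-[(tributylstannyl)methylidene]cyclohex-2-en-1-ol | `CC1=C[C@@H](O)CC(C)(C)\C1=C/[Sn](CCCC)(CCCC)CCCC`
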